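Ring B of the 5,7-dihydroxyflavone half (unit 1) is a 1,3,4-trisubstituted benzene. Chromone C2 sits on C1', para to O4', and C8 of the 7-methoxyflavone half (unit 2) sits on C3'. A 2-silyloxy-3-aryl-1,3-butadiene and a terminal acceptor alkyne deliver exactly this pattern, so ring B is cut at C1'–C2' and C5'–C6'. One Diels–Alder reaction joins both halves, closes the ring as a cyclohexa-1,4-diene and fixes the para relationship, so no biaryl coupling is needed. The diene hangs on C8 of a protected unit 2 flavone and is grown from an allyl group delivered from O7 by Claisen rearrangement. The dienophile is 2-ethynyl-5,7-diisopropoxychromone.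

Key step: step 11

Remark: the target has no stereocentre and its SMILES carries no axial descriptor, so the C3'–C8 biaryl axis is left unassigned; primed locants refer to ring B of unit 1, plain locants to the chromone cores.

Step 1
Reactants: 1 apigenin (5,7-dihydroxy-2-(4-hydroxyphenyl)-4H-chromen-4-one); 2 allyl bromide
Product: 3 7-(allyloxy)-5-hydroxy-2-(4-hydroxyphenyl)-4H-chromen-4-one
Conditions: 2 (1.05 equiv), K2CO3 (1.1 equiv), DMF, rt
Reagents that add atoms: none
Why: Williamson etherification with limiting base, in which the 7-OH (para to the C4 carbonyl, the most acidic phenol) is ionised first, the 5-OH is held in a hydrogen bond to C4=O and the 4'-OH is less acidic, so one equivalent of the reactive halide should go mainly to O7 and any 7,4'-diether is removed by chromatography.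

Step 2
Reactants: 3 7-(allyloxy)-5-hydroxy-2-(4-hydroxyphenyl)-4H-chromen-4-one
Product: 4 7-(allyloxy)-5-isopropoxy-2-(4-isopropoxyphenyl)-4H-chromen-4-one
Conditions: 2-iodopropane (6 equiv), Cs2CO3 (4 equiv), DMF, 60 °C
Reagents that add atoms: 2-iodopropane, CC(C)I
Why: Williamson etherification pushed with excess secondary iodide, Cs2CO3 and heat, which the chelated 5-OH requires, while the allyl ether and the pyrone ring are inert to carbonate in DMF.

Step 3
Reactants: 4 7-(allyloxy)-5-isopropoxy-2-(4-isopropoxyphenyl)-4H-chromen-4-one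
Product: 5 8-allyl-7-hydroxy-5-isopropoxy-2-(4-isopropoxyphenyl)-4H-chromen-4-one
Conditions: PhNEt2, 200 °C, Ar
Reagents that add atoms: none
Why: Aromatic Claisen rearrangement ([3,3]-sigmatropic shift, then rearomatisation) that should favour C8, because the fused pyrone gives C7–C8 the higher double-bond character (7-allyloxychromones and 7-allyloxycoumarins give 8-allyl products), alkylation of O5 removes the chelate that would steer towards C6, and the bulky 5-isopropoxy group screens C6.

Step 4
Reactants: 5 8-allyl-7-hydroxy-5-isopropoxy-2-(4-isopropoxyphenyl)-4H-chromen-4-one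
Product: 6 8-allyl-5-isopropoxy-2-(4-isopropoxyphenyl)-7-methoxy-4H-chromen-4-one
Conditions: MeI (2 equiv), K2CO3 (2 equiv), acetone, reflux
Reagents that add atoms: iodomethane, CI
Why: Williamson O-methylation of the only free phenol, which installs the 7-OMe of the target and also prevents O7 from attacking the palladium-activated allyl group in the next step.

Step 5
Reactants: 6 8-allyl-5-isopropoxy-2-(4-isopropoxyphenyl)-7-methoxy-4H-chromen-4-one
Product: 7 5-isopropoxy-2-(4-isopropoxyphenyl)-7-methoxy-8-(2-oxopropyl)-4H-chromen-4-one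
Conditions: PdCl2 (10 mol %), CuCl (50 mol %), O2 (1 atm), DMF/H2O 7:1, rt
Reagents that add atoms: water, O
Why: Wacker–Tsuji oxidation, in which Markovnikov hydroxypalladation of the terminal alkene and β-hydride elimination give the methyl ketone, the normal outcome for allylarenes, with aryl ethers and the flavone core untouched.

Step 6
Reactants: 7 5-isopropoxy-2-(4-isopropoxyphenyl)-7-methoxy-8-(2-oxopropyl)-4H-chromen-4-one
Product: 9 5-isopropoxy-2-(4-isopropoxyphenyl)-7-methoxy-8-(3-oxobut-1-en-2-yl)-4H-chromen-4-one, via Mannich base 8 (not isolated)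
Conditions: (CH2O)n (3 equiv), iPr2NH·CF3CO2H (1 equiv), CF3CO2H (10 mol %), THF, reflux
Reagents that add atoms: paraformaldehyde (formaldehyde equivalent), C=O
Why: Mannich condensation followed by β-elimination of the amine (α-methylenation of a ketone), in which the benzylic CH2 is the more acidic and more readily enolised α-position of an arylacetone and takes up the iminium ion, after which the bulky amine leaves spontaneously and the transient stereocentre of 8 disappears.

Step 7
Reactants: 9 5-isopropoxy-2-(4-isopropoxyphenyl)-7-methoxy-8-(3-oxobut-1-en-2-yl)-4H-chromen-4-one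
Product: 10 8-[3-(tert-butyldimethylsilyloxy)buta-1,3-dien-2-yl]-5-isopropoxy-2-(4-isopropoxyphenyl)-7-methoxy-4H-chromen-4-one
Conditions: TBSOTf (2 equiv), Et3N (4 equiv), CH2Cl2, 0 °C; cold aq NaHCO3 work-up, Et3N-deactivated silica
Reagents that add atoms: tert-butyldimethylsilyl trifluoromethanesulfonate, CC(C)(C)[Si](C)(C)OS(=O)(=O)C(F)(F)F
Why: Soft enolisation and O-silylation of a methyl enone, the standard entry to 2-silyloxy-1,3-dienes, in which only the CH3 group carries enolisable hydrogens and any silylation of the flavone carbonyl is reversible and lost on work-up.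

Step 8
Reactants: 11 2,4,6-trihydroxyacetophenone
Product: 12 1-(2-hydroxy-4,6-diisopropoxyphenyl)ethan-1-one
Conditions: 2-bromopropane (2.4 equiv), K2CO3 (2.5 equiv), DMF, 60 °C
Reagents that add atoms: 2-bromopropane, CC(C)Br
Why: Williamson etherification that stops after two alkylations, because the remaining phenol is hydrogen-bonded to the acetyl group and too unreactive towards a secondary bromide under these conditions.

Step 9
Reactants: 12 1-(2-hydroxy-4,6-diisopropoxyphenyl)ethan-1-one; 13 ethyl diethoxyacetate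
Product: 16 5,7-diisopropoxy-4-oxo-4H-chromene-2-carbaldehyde, via 1,3-diketone 14 (not isolated), via diethyl acetal 15 (not isolated)
Conditions: NaH (3.5 equiv), 13 (1.5 equiv), THF, 0 °C → reflux; then 3 M aq HCl/THF, 50 °C
Reagents that add atoms: water, O
Why: Crossed Claisen condensation of the ketone enolate with the activated ester, then acid-catalysed cyclodehydration of the o-hydroxyaryl 1,3-diketone (the classical chromone synthesis) and acetal hydrolysis in the same medium, which reaches the aldehyde level without a separate oxidation and leaves aryl isopropyl ethers intact in dilute aqueous acid.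

Step 10
Reactants: 16 5,7-diisopropoxy-4-oxo-4H-chromene-2-carbaldehyde
Product: 17 2-ethynyl-5,7-diisopropoxy-4H-chromen-4-one
Conditions: dimethyl (1-diazo-2-oxopropyl)phosphonate (1.2 equiv), K2CO3 (2 equiv), MeOH/THF, 0 °C → rt, short reaction time
Reagents that add atoms: dimethyl (1-diazo-2-oxopropyl)phosphonate, CC(=O)C(=[N+]=[N-])P(=O)(OC)OC
Why: Seyferth–Gilbert homologation in the Ohira–Bestmann variant, in which the diazophosphonate anion olefinates the very electrophilic aldehyde, N2 is lost and a 1,2-hydrogen shift gives the terminal alkyne, the two alkoxy donors on ring A tempering the electrophilicity of the pyrone towards methoxide.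

Step 11
Reactants: 10 8-[3-(tert-butyldimethylsilyloxy)buta-1,3-dien-2-yl]-5-isopropoxy-2-(4-isopropoxyphenyl)-7-methoxy-4H-chromen-4-one; 17 2-ethynyl-5,7-diisopropoxy-4H-chromen-4-one
Product: 18 8-[2-(tert-butyldimethylsilyloxy)-5-(5,7-diisopropoxy-4-oxo-4H-chromen-2-yl)cyclohexa-1,4-dien-1-yl]-5-isopropoxy-2-(4-isopropoxyphenyl)-7-methoxy-4H-chromen-4-one
Conditions: 17 (1.5 equiv), BHT (5 mol %), o-xylene (1 M), 145 °C, Ar; used crude after evaporation
Reagents that add atoms: none
Why: A thermal, normal-electron-demand [4+2] cycloaddition, concerted but asynchronous, in which the HOMO of silyloxydiene 10 overlaps with the LUMO of the alkyne of 17, lowered by conjugation through C2=C3 to the C4 carbonyl. The closest known reaction type is the Diels–Alder reaction of 2-silyloxy-1,3-butadienes with acetylenic ketones and esters, which gives 1-silyloxycyclohexa-1,4-dienes with the acceptor para to oxygen. The one new ring, the six-membered carbocycle that becomes ring B of unit 1, closes by intermolecular suprafacial addition of the s-cis diene across one π bond of the alkyne, C5'–C6' forming ahead of C1'–C2'. No stereocentre arises, since the four bonding carbons end as two ring CH2 groups and two sp2 carbons. Regioselectivity is the demand: the CH2 terminus next to the silyloxy-bearing carbon has the largest HOMO coefficient and pairs with the unsubstituted alkyne carbon, the vinylogous acceptor site, while the rival directing effect of the aryl group on the neighbouring diene carbon is small because the di-ortho-substituted flavone ring is twisted out of the diene plane. Site selectivity follows from the terminal alkyne being the only unhindered π acceptor, the C2=C3 bonds of both pyrone rings being trisubstituted and deactivated by the ring oxygen.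

Step 12
Reactants: 18 the cyclohexa-1,4-diene adduct
Product: 19 8-[2-(tert-butyldimethylsilyloxy)-5-(5,7-diisopropoxy-4-oxo-4H-chromen-2-yl)phenyl]-5-isopropoxy-2-(4-isopropoxyphenyl)-7-methoxy-4H-chromen-4-one
Conditions: DDQ (1.2 equiv), PhMe, rt
Reagents that add atoms: none
Why: Dehydrogenative aromatisation with DDQ, in which hydride abstraction from a doubly allylic CH2 gives a cation stabilised by the silyl enol ether and proton loss delivers the arene, the aryl alkyl ethers being inert at room temperature.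

Step 13
Reactants: 19 the aryl silyl ether
Product: 20 8-[2-hydroxy-5-(5,7-diisopropoxy-4-oxo-4H-chromen-2-yl)phenyl]-5-isopropoxy-2-(4-isopropoxyphenyl)-7-methoxy-4H-chromen-4-one
Conditions: TBAF (1.2 equiv), AcOH (1.2 equiv), THF, 0 °C
Reagents that add atoms: none
Why: Fluoride-induced cleavage of an aryl silyl ether, buffered with AcOH to keep basic phenoxide away from the pyrone rings and run as its own step because a hindered aryl silyl ether cannot be relied on to fall to BCl3.

Step 14
Reactants: 20 the tetra-O-isopropyl phenol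
Product: 21 target
Conditions: BCl3 (1 M in CH2Cl2, 12 equiv), CH2Cl2, −78 °C → rt; then ice/1 M aq HCl
Reagents that add atoms: none
Why: Lewis-acid dealkylation, in which BCl3 cleaves aryl isopropyl ethers by chloride capture of the secondary alkyl group (fastest at the two O5 ethers through chelation to C4=O), whereas an unchelated aryl methyl ether such as 7-OMe needs a stronger reagent or heat and should survive.

Compound list
1 | apigenin, 5,7-dihydroxy-2-(4-hydroxyphenyl)-4H-chromen-4-one | O=c1cc(-c2ccc(O)cc2)oc2cc(O)cc(O)c12 | starting material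
2 | allyl bromide | C=CCBr | starting material
3 | 7-(allyloxy)-5-hydroxy-2-(4-hydroxyphenyl)-4H-chromen-4-one | C=CCOc1cc(O)c2c(=O)cc(-c3ccc(O)cc3)oc2c1 | intermediate
4 | 7-(allyloxy)-5-isopropoxy-2-(4-isopropoxyphenyl)-4H-chromen-4-one | C=CCOc1cc(OC(C)C)c2c(=O)cc(-c3ccc(OC(C)C)cc3)oc2c1 | intermediate
5 | 8-allyl-7-hydroxy-5-isopropoxy-2-(4-isopropoxyphenyl)-4H-chromen-4-one | C=CCc1c(O)cc(OC(C)C)c2c(=O)cc(-c3ccc(OC(C)C)cc3)oc12 | intermediate
6 | 8-allyl-5-isopropoxy-2-(4-isopropoxyphenyl)-7-methoxy-4H-chromen-4-one | C=CCc1c(OC)cc(OC(C)C)c2c(=O)cc(-c3ccc(OC(C)C)cc3)oc12 | intermediate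
7 | 5-isopropoxy-2-(4-isopropoxyphenyl)-7-methoxy-8-(2-oxopropyl)-4H-chromen-4-one | CC(=O)Cc1c(OC)cc(OC(C)C)c2c(=O)cc(-c3ccc(OC(C)C)cc3)oc12 | intermediate
8 | 8-[1-(diisopropylamino)-3-oxobutan-2-yl]-5-isopropoxy-2-(4-isopropoxyphenyl)-7-methoxy-4H-chromen-4-one (racemic Mannich base) | CC(=O)C(CN(C(C)C)C(C)C)c1c(OC)cc(OC(C)C)c2c(=O)cc(-c3ccc(OC(C)C)cc3)oc12 | intermediate
9 | 5-isopropoxy-2-(4-isopropoxyphenyl)-7-methoxy-8-(3-oxobut-1-en-2-yl)-4H-chromen-4-one | CC(=O)C(=C)c1c(OC)cc(OC(C)C)c2c(=O)cc(-c3ccc(OC(C)C)cc3)oc12 | intermediate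
10 | 8-[3-(tert-butyldimethylsilyloxy)buta-1,3-dien-2-yl]-5-isopropoxy-2-(4-isopropoxyphenyl)-7-methoxy-4H-chromen-4-one | C=C(O[Si](C)(C)C(C)(C)C)C(=C)c1c(OC)cc(OC(C)C)c2c(=O)cc(-c3ccc(OC(C)C)cc3)oc12 | intermediate
11 | 2,4,6-trihydroxyacetophenone | CC(=O)c1c(O)cc(O)cc1O | starting material
12 | 1-(2-hydroxy-4,6-diisopropoxyphenyl)ethan-1-one | CC(=O)c1c(O)cc(OC(C)C)cc1OC(C)C | intermediate
13 | ethyl diethoxyacetate | CCOC(OCC)C(=O)OCC | starting material
14 | 4,4-diethoxy-1-(2-hydroxy-4,6-diisopropoxyphenyl)butane-1,3-dione | CCOC(OCC)C(=O)CC(=O)c1c(O)cc(OC(C)C)cc1OC(C)C | intermediate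
15 | 2-(diethoxymethyl)-5,7-diisopropoxy-4H-chromen-4-one | CCOC(OCC)c1cc(=O)c2c(OC(C)C)cc(OC(C)C)cc2o1 | intermediate
16 | 5,7-diisopropoxy-4-oxo-4H-chromene-2-carbaldehyde | O=Cc1cc(=O)c2c(OC(C)C)cc(OC(C)C)cc2o1 | intermediate
17 | 2-ethynyl-5,7-diisopropoxy-4H-chromen-4-one | C#Cc1cc(=O)c2c(OC(C)C)cc(OC(C)C)cc2o1 | intermediate
18 | 8-[2-(tert-butyldimethylsilyloxy)-5-(5,7-diisopropoxy-4-oxo-4H-chromen-2-yl)cyclohexa-1,4-dien-1-yl]-5-isopropoxy-2-(4-isopropoxyphenyl)-7-methoxy-4H-chromen-4-one | CC(C)(C)[Si](C)(C)OC1=C(CC(=CC1)c1cc(=O)c2c(OC(C)C)cc(OC(C)C)cc2o1)c1c(OC)cc(OC(C)C)c2c(=O)cc(-c3ccc(OC(C)C)cc3)oc12 | intermediate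
19 | 8-[2-(tert-butyldimethylsilyloxy)-5-(5,7-diisopropoxy-4-oxo-4H-chromen-2-yl)phenyl]-5-isopropoxy-2-(4-isopropoxyphenyl)-7-methoxy-4H-chromen-4-one | CC(C)(C)[Si](C)(C)Oc1ccc(-c2cc(=O)c3c(OC(C)C)cc(OC(C)C)cc3o2)cc1-c1c(OC)cc(OC(C)C)c2c(=O)cc(-c3ccc(OC(C)C)cc3)oc12 | intermediate
20 | 8-[2-hydroxy-5-(5,7-diisopropoxy-4-oxo-4H-chromen-2-yl)phenyl]-5-isopropoxy-2-(4-isopropoxyphenyl)-7-methoxy-4H-chromen-4-one | Oc1ccc(-c2cc(=O)c3c(OC(C)C)cc(OC(C)C)cc3o2)cc1-c1c(OC)cc(OC(C)C)c2c(=O)cc(-c3ccc(OC(C)C)cc3)oc12 | intermediate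
21 | target | COc1cc(O)c2c(=O)cc(-c3ccc(O)cc3)oc2c1-c1cc(-c2cc(=O)c3c(O)cc(O)cc3o2)ccc1O | target

Total step count: 14.
Longest linear sequence: 11 (steps 1–7, then 11–14). The dienophile branch (steps 8–10) is made in parallel.

Steps most likely to fail

Step 11. The alkyne is activated only through a vinylogous carbonyl, and the 2,3-disubstituted diene may populate its s-cis form poorly. The cycloaddition may therefore be slower than desilylation or polymerisation of the partners, or the regiochemistry may erode.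
- The fallback sets out from diene 10 and acetophenone 12 and comes back at 19.
- Diene 10 is heated with methyl propiolate, a fully activated acetylenic ester for which para-selective addition of 2-silyloxydienes is established. This gives methyl 4-(tert-butyldimethylsilyloxy)-3-[5-isopropoxy-2-(4-isopropoxyphenyl)-7-methoxy-4-oxo-4H-chromen-8-yl]cyclohexa-1,4-diene-1-carboxylate F1.
- DDQ in toluene aromatises it to the corresponding methyl benzoate F2.
- The dianion of 12 (LiN(SiMe3)2, THF, −78 °C → rt) is acylated by F2 to the 1-(2-hydroxy-4,6-diisopropoxyphenyl)-3-aryl-propane-1,3-dione F3.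
- Cyclodehydration (p-TsOH, toluene, 80 °C) then builds the unit 1 chromone onto the finished ring B and gives 19.

Step 10. Methoxide or the diazophosphonate anion may add to the electrophilic pyrone or to the newly formed acceptor alkyne. The possible pathways are conjugate addition, ring opening and dipolar cycloaddition.
- The fallback sets out from aldehyde 16 and comes back at 17, with no alkoxide and no diazo reagent.
- Ramirez olefination (CBr4, PPh3, CH2Cl2, 0 °C) gives 2-(2,2-dibromovinyl)-5,7-diisopropoxy-4H-chromen-4-one F4.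
- Stereoselective hydrogenolysis of the less hindered C–Br bond (Bu3SnH, Pd(PPh3)4, toluene, rt) gives (Z)-2-(2-bromovinyl)-5,7-diisopropoxy-4H-chromen-4-one F5.
- The anti-disposed H and Br of F5 are then eliminated with DBU in CH2Cl2 to give 17.

Step 6. Aminomethylation may stall at the crowded benzylic carbon or drift to the methyl group, and the enone may take up a second formaldehyde or oligomerise.
- The fallback sets out from 6 and comes back at 9, using a carbonyl compound that has only one α-position.
- Lemieux–Johnson cleavage (OsO4 cat., NaIO4, 2,6-lutidine, dioxane/H2O) gives 2-[5-isopropoxy-2-(4-isopropoxyphenyl)-7-methoxy-4-oxo-4H-chromen-8-yl]acetaldehyde F6.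
- Amine-catalysed α-methylenation of this aldehyde (aq HCHO, pyrrolidine/propionic acid, iPrOH, 45 °C) gives the 2-arylacrolein F7.
- MeMgBr (THF, −78 °C, aldehyde-selective) gives the racemic 8-(3-hydroxybut-1-en-2-yl)flavone F8.
- MnO2 in CH2Cl2 oxidises the allylic alcohol to 9.

Further compounds
F1 | step 11 | methyl 4-(tert-butyldimethylsilyloxy)-3-[5-isopropoxy-2-(4-isopropoxyphenyl)-7-methoxy-4-oxo-4H-chromen-8-yl]cyclohexa-1,4-diene-1-carboxylate | COC(=O)C1=CCC(O[Si](C)(C)C(C)(C)C)=C(C1)c1c(OC)cc(OC(C)C)c2c(=O)cc(-c3ccc(OC(C)C)cc3)oc12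
F2 | step 11 | methyl 4-(tert-butyldimethylsilyloxy)-3-[5-isopropoxy-2-(4-isopropoxyphenyl)-7-methoxy-4-oxo-4H-chromen-8-yl]benzoate | COC(=O)c1ccc(O[Si](C)(C)C(C)(C)C)c(c1)-c1c(OC)cc(OC(C)C)c2c(=O)cc(-c3ccc(OC(C)C)cc3)oc12
F3 | step 11 | 1-(2-hydroxy-4,6-diisopropoxyphenyl)-3-{4-(tert-butyldimethylsilyloxy)-3-[5-isopropoxy-2-(4-isopropoxyphenyl)-7-methoxy-4-oxo-4H-chromen-8-yl]phenyl}propane-1,3-dione | CC(C)Oc1cc(O)c(C(=O)CC(=O)c2ccc(O[Si](C)(C)C(C)(C)C)c(c2)-c2c(OC)cc(OC(C)C)c3c(=O)cc(-c4ccc(OC(C)C)cc4)oc23)c(OC(C)C)c1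
F4 | step 10 | 2-(2,2-dibromovinyl)-5,7-diisopropoxy-4H-chromen-4-one | BrC(Br)=Cc1cc(=O)c2c(OC(C)C)cc(OC(C)C)cc2o1
F5 | step 10 | (Z)-2-(2-bromovinyl)-5,7-diisopropoxy-4H-chromen-4-one | Br/C=C\c1cc(=O)c2c(OC(C)C)cc(OC(C)C)cc2o1
F6 | step 6 | 2-[5-isopropoxy-2-(4-isopropoxyphenyl)-7-methoxy-4-oxo-4H-chromen-8-yl]acetaldehyde | O=CCc1c(OC)cc(OC(C)C)c2c(=O)cc(-c3ccc(OC(C)C)cc3)oc12
F7 | step 6 | 2-[5-isopropoxy-2-(4-isopropoxyphenyl)-7-methoxy-4-oxo-4H-chromen-8-yl]prop-2-enal | C=C(C=O)c1c(OC)cc(OC(C)C)c2c(=O)cc(-c3ccc(OC(C)C)cc3)oc12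
F8 | step 6 | 8-(3-hydroxybut-1-en-2-yl)-5-isopropoxy-2-(4-isopropoxyphenyl)-7-methoxy-4H-chromen-4-one (racemic) | CC(O)C(=C)c1c(OC)cc(OC(C)C)c2c(=O)cc(-c3ccc(OC(C)C)cc3)oc12
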